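**Remark on the chemistry.** Positions are given in cembrane numbering: C1 lactone β-carbon, C2 lactone O–CH, C3–C4 oxirane, C14 acetoxy carbon, C15/C16/C17 lactone α-carbon, carbonyl and exo-methylene, C18/C19/C20 the methyls on C4/C8/C12. Chloroacetaldehyde 15 is assumed to be used as the anhydrous monomer distilled from its commercial aqueous solution, and the silyl bromide 5 is taken as a catalogue compound.

## Analysis of the target

Target 33 is a cembranolide: a 14-membered carbocycle (C1–C14) with a trans-fused α-methylene-γ-butyrolactone across C1–C2 (C15, C16, C17), a trisubstituted oxirane at C3–C4, two E trisubstituted olefins (C7=C8, C11=C12) and an acetate on C14. The five stereocentres are contiguous (C14, C1, C2, C3, C4) with configuration 14S,1R,2S,3R,4R. Along the backbone C13–C14–C1–C2–C3 the oxygen on C14, the C15 branch on C1 and the oxygen on C2 are all syn; the oxygens on C2 and C3 are threo; in the oxirane C2 is cis to the C18 methyl. The other half of the ring, C5 to C13, has no stereocentre and carries only the geometry of the two olefins. Sensitive groups are the exo-methylene lactone (Michael acceptor), the oxirane with its tertiary C4–O bond (acid), and the C14 oxygen, which like O2 is γ to C16 and can take over the lactone once it is a free alkoxide. The hard points are closing a 14-membered carbocycle while fixing a trisubstituted olefin geometry, and telling the two γ-oxygens apart. The strategy rests on the array O–C14–C13H2–C12(CH3)=C11H: the C14 carbinol is homoallylic to the E olefin that bears C20, which is what syn addition of hydrogen and of an oxirane-derived C13 across a methyl-capped C11≡C12 alkyne leaves behind.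

## Retrosynthetic reasoning

**33 to 27 (acetyl C–O on C14, C15=C17).** The acetate and the exo-methylene are removed first. An enoate would itself couple with the alkyne under nickel, and an acetate would not survive the lactone enolate needed for methylenation. So 33 comes from alcohol 32, 32 from silyl ether 31, 31 from the saturated lactone 28 by aminomethylation and elimination, and 28 from the macrocyclic alcohol 27. The ring-closing substrate then carries only inert groups, at the price of a four-step end game.

**27 to 26 (C12–C13).** The ring is opened between the methyl-bearing olefin carbon and the methylene next to the carbinol, giving the epoxy alkyne 26. Cutting here makes ring closure, olefin construction and placement of C20 one event and creates no stereocentre, since C14 keeps its oxygen. The forward step must open the monosubstituted oxirane at C13, bond it to C12 and not C11, add hydrogen to C11 syn, and leave the C3–C4 oxirane and the lactone alone.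

**26 to 25 to 24 (O2–C16, then the C3–C4 oxirane).** The lactone is opened to the γ-hydroxy tert-butyl ester 25 so that O2 is a free allylic hydroxyl in 24. Only a free hydroxyl can steer the oxidant to C3=C4 in the presence of C7=C8 and set the threo relationship. In 25 the other γ-oxygen, O14, is already locked in the terminal oxirane, so only O2 can lactonise. The forward steps must epoxidise one of two trisubstituted olefins on one face and then acylate O2 without acid.

**24 to 23 to 21 (O14–C13, then C2–H).** The terminal oxirane is traced to chlorohydrin 23; the C14–O bond is never broken, so C14 is that of the carbinol. The all-syn triad of 23 is the retron of a 1,3-syn reduction of a β-hydroxy ketone, which leads to enone 21. Adding the alkenyl group to an aldehyde instead would depend on Felkin control by a weakly biased α-centre.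

**21 to 18 and 10 (C2–C3).** Enone 21 is cut at the acyl–alkenyl bond into Weinreb amide 18 and the alkenyllithium 19 made from iodide 10. This is the convergent cut: 18 carries the two aldol centres from which the other three follow, and 10 carries only olefin geometry.

**18 to 17 to 14 and 15; 14 to 11 and 12 (C1–C14).** An auxiliary-controlled syn aldol between the succinate imide 14 and chloroacetaldehyde 15 sets C1 and C14 together and brings C13 with its leaving group. C15–C16 arrive as a tert-butyl ester, chosen because it neither enolises nor lactonises with O14. Imide 14 is the acylation product of 12 with 11.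

**10 to 8 to 7 to 4 and 5; 4 to 2 to 1.** Each E methyl olefin is the retron of a zirconium-catalysed methylalumination of a terminal alkyne followed by iodination. The C6–C7 bond between the two units is an sp3–sp2 cross-coupling of 4 with the zinc reagent 6 from 5. The methyl-capped alkyne is introduced at the start by methylating 1 to 2.

## Alternatives that were turned down

**Alternative 1: ring contraction at C5–C6.**
- Disconnection: C5–C6, with the carbocycle derived from the 16-membered allyl β-keto ester macrolactone A1, in which a carboxylate bridges C5 and C6.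
- Forward key step: Pd(PPh3)4 (zerovalent palladium) ionises the allylic C6–O bond of A1, decarboxylation unveils the C5 enolate of the C4 ketone, and recombination at C6 gives the 14-membered ketone A2.
- For it: the large ring is first made by a dependable macrolactonisation. The C–C bond then forms inside an ion pair between two methylenes far from any stereocentre. Both steps are known reaction types, so on precedent it is stronger than the chosen closure.
- Against it: the π-allyl unit C6–C7–C8 can be attacked at C8 or lose its E geometry by syn–anti exchange. Enolate equilibration towards C3 would expel the lactone oxygen on C2. A2 still lacks C18 and the oxirane, so methyl addition to the ring ketone (a new facial problem at C4), ether cleavage, activation of O3 and closure with inversion must follow before the same lactone and acetate end game.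
- Comparison: the chosen route reaches the ring with oxirane, C18 and all five stereocentres in place and needs four steps afterwards, against roughly twice as many from A2. What it gives up is precedent for the ring-forming step.

**Alternative 2: alkyne metathesis at C11–C12.**
- Disconnection: the C11=C12 olefin is traced to a ring alkyne and C20 to a late methyl; the ring is opened to diyne A3 with two methyl-capped alkynes.
- Forward key step: Mo(≡CC6H4OMe)(OSiPh3)3 metathesises the two alkynes of A3, the methyl caps leave as a volatile alkyne, and cycloalkyne A4 results. The C14 hydroxyl then directs a ruthenium-catalysed trans-hydrostannation (tin on C12), and tin is exchanged for methyl to give 32 of the present route.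
- For it: ring-closing alkyne metathesis is the most dependable entry to a 14-membered carbocycle and raises no geometry issue. The catalyst ignores olefins, so the exo-methylene lactone may already be present. Only three steps follow ring closure (hydrostannation, methylation, acetylation) against five here. On reliability and on the post-cyclisation count it is the stronger plan.
- Against it: the olefin needs two further metal-mediated steps with stoichiometric tin. Regiocontrol rests on a homopropargylic, not a propargylic, hydroxyl. Tin hydride and the palladium/copper methylation must spare the exo-methylene lactone. A3 needs C13 as a propargylic carbon next to the carbinol, which means an extra alkynylation on the stereo-rich fragment.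
- Comparison: the chosen closure makes ring, E olefin and the methyl-bearing carbon in one step, without tin, from an oxirane that already carries the C14 configuration. The metathesis sequence is kept as the fallback for that step.

**Alternative 3: diene–aldehyde closure at C13–C14.**
- Disconnection: C13–C14, to aldehyde A5 with C14 as a formyl group on C1 and a 2-methyl-1,3-diene spanning C10–C13.
- Forward key step: Ni(cod)2/PPh3 (zerovalent nickel) with Et3SiH joins the aldehyde carbon to the diene terminus C13, delivers hydride to C10, forms the C11=C12 olefin and silylates O14, giving A6.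
- For it: A6 is identical with 28, so the silylation step of the present route is saved. On that point it is stronger.
- Against it: C14 is created during the macrocyclisation with only 1,2-induction from C1. The formyl group sits on the epimerisable C1. The olefin geometry depends on the syn/anti preference of a 2-methyl-substituted allylnickel. Macrocyclic precedent is as thin as for the chosen step.
- Comparison: the chosen step inherits C14 from an auxiliary-controlled aldol and gets the E geometry from syn addition, so the uncertain step sets neither a stereocentre nor a geometry by substrate bias.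

Key step: step 14

## Route

Step 1
Reactants: 1 hexa-1,5-diyne
Product: 2 hepta-1,5-diyne
Conditions: 1 (3 equiv), n-BuLi (1 equiv), THF, −78 °C; MeI, −78 °C → rt; fractional distillation
Reagents that add atoms: iodomethane, CI
Why: C-alkylation of a lithium acetylide; the excess of diyne should suppress double methylation, and the three hydrocarbons differ enough in boiling point to be separated.

Step 2
Reactants: 2 hepta-1,5-diyne
Product: 4 (1E)-1-iodo-2-methylhept-1-en-5-yne, via alkenylalane 3 (not isolated)
Conditions: AlMe3 (2 equiv), Cp2ZrCl2 (0.2 equiv), CH2Cl2, 0 °C → rt; then I2, THF, −30 → 0 °C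
Reagents that add atoms: trimethylaluminium, C[Al](C)C; iodine, II
Why: Negishi zirconium-catalysed carboalumination adds methyl and aluminium syn across the terminal alkyne with aluminium on the terminal carbon, and iodinolysis with retention gives the E iodide. The internal methyl-capped alkyne reacts much more slowly and should be left untouched.

Step 3
Reactants: 4 (1E)-1-iodo-2-methylhept-1-en-5-yne; 5 (4-bromobut-1-yn-1-yl)trimethylsilane
Product: 7 trimethyl[(5E)-6-methylundec-5-ene-1,9-diyn-1-yl]silane, via alkylzinc bromide 6 (not isolated)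
Conditions: 5, Zn dust, LiCl, THF, 50 °C; then 4, Pd(PPh3)4 (5 mol%), THF, rt → 40 °C
Reagents that add atoms: none
Why: Negishi sp3–sp2 cross-coupling of a homopropargylic zinc reagent with an alkenyl iodide proceeds with retention of olefin geometry; the silyl cap keeps the new alkyne out of the reaction.

Step 4
Reactants: 7 trimethyl[(5E)-6-methylundec-5-ene-1,9-diyn-1-yl]silane
Product: 8 (5E)-6-methylundec-5-ene-1,9-diyne
Conditions: K2CO3 (0.3 equiv), MeOH, rt
Reagents that add atoms: none
Why: Methanolysis of the alkynyl–silicon bond under mild base frees the terminal alkyne without touching the olefin or the internal alkyne.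

Step 5
Reactants: 8 (5E)-6-methylundec-5-ene-1,9-diyne
Product: 10 (1E,5E)-1-iodo-2,6-dimethylundeca-1,5-dien-9-yne, via alkenylalane 9 (not isolated)
Conditions: AlMe3 (2 equiv), Cp2ZrCl2 (0.2 equiv), CH2Cl2, 0 °C → rt; then I2, THF, −30 → 0 °C
Reagents that add atoms: trimethylaluminium, C[Al](C)C; iodine, II
Why: Second Negishi carboalumination–iodination, again selective for the terminal over the internal alkyne, sets the C3=C4 olefin as E with iodine cis to the new methyl.

Step 6
Reactants: 11 4-tert-butoxy-4-oxobutanoic acid; 12 (4R)-4-benzyl-1,3-oxazolidin-2-one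
Product: 14 tert-butyl 4-[(4R)-4-benzyl-2-oxo-1,3-oxazolidin-3-yl]-4-oxobutanoate, via mixed pivalic anhydride 13 (not isolated)
Conditions: PivCl, Et3N, THF, −20 °C; then 12, LiCl, −20 °C → rt
Reagents that add atoms: none
Why: N-acylation through the mixed anhydride, which is attacked at the unhindered succinyl carbonyl; a standard way to load an oxazolidinone auxiliary.

Step 7
Reactants: 14 tert-butyl 4-[(4R)-4-benzyl-2-oxo-1,3-oxazolidin-3-yl]-4-oxobutanoate; 15 chloroacetaldehyde
Product: 17 tert-butyl (3R,4R)-3-{[(4R)-4-benzyl-2-oxo-1,3-oxazolidin-3-yl]carbonyl}-5-chloro-4-hydroxypentanoate, via Z boron enolate 16 (not isolated)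
Conditions: Bu2BOTf, i-Pr2NEt, CH2Cl2, 0 °C; 15, −78 → 0 °C; pH 7 buffer, MeOH, H2O2, 0 °C
Reagents that add atoms: none
Why: Evans syn aldol: the Z boron enolate adds through a closed chair transition state, and the (R)-benzyl group blocks one enolate face, setting C1 and C14 together as 3R,4R. The tert-butyl ester is neither enolised nor attacked by the new hydroxyl.

Step 8
Reactants: 17 tert-butyl (3R,4R)-3-{[(4R)-4-benzyl-2-oxo-1,3-oxazolidin-3-yl]carbonyl}-5-chloro-4-hydroxypentanoate
Product: 18 tert-butyl (3R,4R)-5-chloro-4-hydroxy-3-[methoxy(methyl)carbamoyl]pentanoate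
Conditions: MeNH(OMe)·HCl, AlMe3, CH2Cl2, −20 → 0 °C
Reagents that add atoms: N,O-dimethylhydroxylamine hydrochloride, CNOC.Cl
Why: Aluminium amide transamination of the imide, assisted by the neighbouring aluminium alkoxide, gives the Weinreb amide and returns the auxiliary; the hindered ester should not react.

Step 9
Reactants: 18 tert-butyl (3R,4R)-5-chloro-4-hydroxy-3-[methoxy(methyl)carbamoyl]pentanoate; 10 (1E,5E)-1-iodo-2,6-dimethylundeca-1,5-dien-9-yne
Product: 21 tert-butyl (3R,5E,9E)-3-[(1R)-2-chloro-1-hydroxyethyl]-6,10-dimethyl-4-oxopentadeca-5,9-dien-13-ynoate, via alkenyllithium 19 (not isolated), via chloromagnesium alkoxide 20 (not isolated)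
Conditions: 10, t-BuLi (2.05 equiv), Et2O, −78 °C; separately 18, i-PrMgCl (1.0 equiv), THF, −78 °C; combine at −78 °C; aq. NH4Cl at −78 °C
Reagents that add atoms: none
Why: Weinreb ketone synthesis: iodine–lithium exchange keeps the E geometry, the hydroxyl is parked as its magnesium alkoxide, and the alkenyllithium adds once because the chelated tetrahedral adduct lasts until the quench. At −78 °C the tert-butyl ester and the alkyl chloride should not be attacked.

Step 10
Reactants: 21 tert-butyl (3R,5E,9E)-3-[(1R)-2-chloro-1-hydroxyethyl]-6,10-dimethyl-4-oxopentadeca-5,9-dien-13-ynoate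
Product: 23 tert-butyl (3S,4R,5E,9E)-3-[(1R)-2-chloro-1-hydroxyethyl]-4-hydroxy-6,10-dimethylpentadeca-5,9-dien-13-ynoate, via boron chelate 22 (not isolated)
Conditions: Et2BOMe, THF/MeOH (4:1), −78 °C; NaBH4, −78 °C; AcOH; co-evaporation with MeOH
Reagents that add atoms: none
Why: Narasaka–Prasad reduction: boron ties O14 and the ketone into a six-membered chelate and external hydride attacks axially, anti to the pseudo-axial C15 branch on C1, giving the 1,3-syn diol and hence C2 as R. Chelate activation should favour 1,2- over conjugate reduction of the enone.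

Step 11
Reactants: 23 tert-butyl (3S,4R,5E,9E)-3-[(1R)-2-chloro-1-hydroxyethyl]-4-hydroxy-6,10-dimethylpentadeca-5,9-dien-13-ynoate
Product: 24 tert-butyl (3S,4R,5E,9E)-4-hydroxy-6,10-dimethyl-3-[(2R)-oxiran-2-yl]pentadeca-5,9-dien-13-ynoate
Conditions: K2CO3, MeOH, 0 °C
Reagents that add atoms: none
Why: Williamson-type 3-exo-tet closure: the chlorohydrin hydroxyl is the more acidic of the two and its alkoxide displaces the neighbouring primary chloride, so C14 keeps its configuration. Carbonate in methanol at 0 °C should leave the C2 hydroxyl and the tert-butyl ester alone.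

Step 12
Reactants: 24 tert-butyl (3S,4R,5E,9E)-4-hydroxy-6,10-dimethyl-3-[(2R)-oxiran-2-yl]pentadeca-5,9-dien-13-ynoate
Product: 25 tert-butyl (3S,4S)-4-hydroxy-4-{(2R,3R)-3-methyl-3-[(3E)-4-methylnon-3-en-7-yn-1-yl]oxiran-2-yl}-3-[(2R)-oxiran-2-yl]butanoate
Conditions: VO(acac)2 (5 mol%), t-BuOOH (1.5 equiv, in decane), CH2Cl2, 0 °C
Reagents that add atoms: tert-butyl hydroperoxide, CC(C)(C)OO
Why: Hydroxyl-directed epoxidation: the vanadium peroxide bound to O2 reaches only the allylic C3=C4 olefin, leaving C7=C8 and the alkyne. Allylic 1,3-strain between C1 and the C18 methyl (cis to C2) holds H2 in the olefin plane, so oxygen arrives on the O2 face and gives the threo 3R,4R oxirane; the E olefin fixes C4 relative to C3.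

Step 13
Reactants: 25 tert-butyl (3S,4S)-4-hydroxy-4-{(2R,3R)-3-methyl-3-[(3E)-4-methylnon-3-en-7-yn-1-yl]oxiran-2-yl}-3-[(2R)-oxiran-2-yl]butanoate
Product: 26 (4R,5S)-5-{(2R,3R)-3-methyl-3-[(3E)-4-methylnon-3-en-7-yn-1-yl]oxiran-2-yl}-4-[(2R)-oxiran-2-yl]oxolan-2-one
Conditions: KOt-Bu (0.2 equiv), THF, 0 °C; pH 7 buffer
Reagents that add atoms: none
Why: Base-catalysed intramolecular transesterification (5-exo-trig): O2 is the only hydroxyl left and is γ to the ester, so its alkoxide expels tert-butoxide, which carries the chain, and closes the trans-lactone. Payne isomerisation of the epoxy alkoxide is reversible and should drain through the lactone.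

Step 14
Reactants: 26 (4R,5S)-5-{(2R,3R)-3-methyl-3-[(3E)-4-methylnon-3-en-7-yn-1-yl]oxiran-2-yl}-4-[(2R)-oxiran-2-yl]oxolan-2-one
Product: 27 (1R,2S,3R,4R,7E,11E,14S)-3,4-epoxy-14-hydroxycembra-7,11-dien-16,2-olide
Conditions: Ni(cod)2 (20 mol%), PBu3 (40 mol%), Et3B (3 equiv), t-BuOMe, rt, 26 added by syringe pump (final 0.005 M); aq. NH4Cl
Reagents that add atoms: none
Why: Proposed new method: zerovalent nickel, with Et3B as Lewis acid, should open the monosubstituted oxirane at C13, and syn insertion of the C11≡C12 alkyne into the nickel–C13 bond should give a six-membered alkenylnickel alkoxide (divalent nickel) with nickel on C11; ethyl transfer from boron, β-hydride elimination of ethene and C–H reductive elimination then place hydrogen on C11 and return zerovalent nickel. The closest known reaction type is the nickel-catalysed reductive coupling of alkynes with terminal epoxides to E-homoallylic alcohols, established intermolecularly and for closing five- and six-membered rings, but not for a 14-membered carbocycle from an unactivated methyl-capped dialkyl alkyne. The 14-membered ring closes by C12–C13 bond formation, endo with respect to both the alkyne and the oxirane, leaving C20 as the exocyclic methyl of the ring olefin. No stereocentre is formed: the C14–O bond is never broken, so C14 keeps the configuration set in step 7, and syn addition of C13 and hydrogen fixes the olefin as E. The step needs bonding at C12 rather than C11; this is backed by the small methyl terminus, which lets the tether-bearing carbon stay on nickel, by the lower strain of a 14-membered E-cycloalkene compared with a 13-membered ring with an exocyclic ethylidene, and by a small phosphine that should not override these. It also needs chemoselectivity: the trisubstituted C3–C4 oxirane is too hindered for nickel insertion, and the lactone carries no enoate that could couple with the alkyne. Slow addition at high dilution, with the trans-lactone and the E C7=C8 olefin limiting the chain conformations, should favour ring closure over oligomerisation.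

Step 15
Reactants: 27 (1R,2S,3R,4R,7E,11E,14S)-3,4-epoxy-14-hydroxycembra-7,11-dien-16,2-olide
Product: 28 14-O-triethylsilyl ether of 27
Conditions: Et3SiCl, imidazole, DMF, 0 °C → rt
Reagents that add atoms: chlorotriethylsilane, CC[Si](Cl)(CC)CC
Why: Silylation of the secondary alcohol under neutral amine conditions masks O14, which would otherwise be deprotonated in the next step and could attack the lactone carbonyl.

Step 16
Reactants: 28 14-O-triethylsilyl ether of 27
Product: 31 14-O-triethylsilyl ether of (1R,2S,3R,4R,7E,11E,14S)-3,4-epoxy-14-hydroxycembra-7,11,15(17)-trien-16,2-olide, via Mannich base 29 (not isolated), via ammonium iodide 30 (not isolated)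
Conditions: LiN(i-Pr)2, THF, −78 °C; CH2=NMe2+ I−, −78 → 0 °C; MeI, MeOH/CH2Cl2, rt; aq. NaHCO3, CH2Cl2, rt
Reagents that add atoms: dimethylmethyleneiminium iodide, C=[N+](C)C.[I-]
Why: Enolate aminomethylation with Eschenmoser's salt, N-methylation and base-induced elimination of trimethylamine is the standard α-methylenation of γ-butyrolactones. C15 is the only enolisable position and C1 carries no leaving group.

Step 17
Reactants: 31 14-O-triethylsilyl ether of (1R,2S,3R,4R,7E,11E,14S)-3,4-epoxy-14-hydroxycembra-7,11,15(17)-trien-16,2-olide
Product: 32 (1R,2S,3R,4R,7E,11E,14S)-3,4-epoxy-14-hydroxycembra-7,11,15(17)-trien-16,2-olide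
Conditions: Bu4NF/AcOH (1:1), THF, 0 °C → rt
Reagents that add atoms: none
Why: Fluoride cleavage of the triethylsilyl ether, buffered with acetic acid so that no free alkoxide is present to attack the lactone carbonyl or the exo-methylene; the oxirane is stable at this near-neutral pH.

Step 18
Reactants: 32 (1R,2S,3R,4R,7E,11E,14S)-3,4-epoxy-14-hydroxycembra-7,11,15(17)-trien-16,2-olide
Product: 33 (1R,2S,3R,4R,7E,11E,14S)-14-acetoxy-3,4-epoxycembra-7,11,15(17)-trien-16,2-olide (CNP0294029.1)
Conditions: Ac2O, pyridine, DMAP (0.1 equiv), CH2Cl2, 0 °C → rt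
Reagents that add atoms: acetic anhydride, CC(=O)OC(C)=O
Why: DMAP-catalysed acetylation of the secondary alcohol with retention at C14; the conditions are mild enough for the oxirane and the exo-methylene lactone.

## Compound list

1 | hexa-1,5-diyne | C#CCCC#C | starting material
2 | hepta-1,5-diyne | CC#CCCC#C | intermediate
3 | dimethyl[(1E)-2-methylhept-1-en-5-yn-1-yl]alane (formed in the flask) | CC#CCC/C(C)=C/[Al](C)C | intermediate
4 | (1E)-1-iodo-2-methylhept-1-en-5-yne | CC#CCC/C(C)=C/I | intermediate
5 | (4-bromobut-1-yn-1-yl)trimethylsilane | C[Si](C)(C)C#CCCBr | starting material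
6 | [4-(trimethylsilyl)but-3-yn-1-yl]zinc bromide (formed in the flask) | C[Si](C)(C)C#CCC[Zn]Br | intermediate
7 | trimethyl[(5E)-6-methylundec-5-ene-1,9-diyn-1-yl]silane | CC#CCC/C(C)=C/CCC#C[Si](C)(C)C | intermediate
8 | (5E)-6-methylundec-5-ene-1,9-diyne | CC#CCC/C(C)=C/CCC#C | intermediate
9 | [(1E,5E)-2,6-dimethylundeca-1,5-dien-9-yn-1-yl]dimethylalane (formed in the flask) | CC#CCC/C(C)=C/CC/C(C)=C/[Al](C)C | intermediate
10 | (1E,5E)-1-iodo-2,6-dimethylundeca-1,5-dien-9-yne | CC#CCC/C(C)=C/CC/C(C)=C/I | intermediate
11 | 4-tert-butoxy-4-oxobutanoic acid (mono-tert-butyl succinate) | OC(=O)CCC(=O)OC(C)(C)C | starting material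
12 | (4R)-4-benzyl-1,3-oxazolidin-2-one | O=C1N[C@H](Cc2ccccc2)CO1 | starting material
13 | 4-tert-butoxy-4-oxobutanoic 2,2-dimethylpropanoic anhydride (formed in the flask) | CC(C)(C)OC(=O)CCC(=O)OC(=O)C(C)(C)C | intermediate
14 | tert-butyl 4-[(4R)-4-benzyl-2-oxo-1,3-oxazolidin-3-yl]-4-oxobutanoate | CC(C)(C)OC(=O)CCC(=O)N1[C@H](Cc2ccccc2)COC1=O | intermediate
15 | chloroacetaldehyde | ClCC=O | starting material
16 | tert-butyl (3Z)-4-[(4R)-4-benzyl-2-oxo-1,3-oxazolidin-3-yl]-4-[(dibutylboranyl)oxy]but-3-enoate (formed in the flask) | CCCCB(CCCC)O/C(=C\CC(=O)OC(C)(C)C)N1[C@H](Cc2ccccc2)COC1=O | intermediate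
17 | tert-butyl (3R,4R)-3-{[(4R)-4-benzyl-2-oxo-1,3-oxazolidin-3-yl]carbonyl}-5-chloro-4-hydroxypentanoate | CC(C)(C)OC(=O)C[C@H]([C@@H](O)CCl)C(=O)N1[C@H](Cc2ccccc2)COC1=O | intermediate
18 | tert-butyl (3R,4R)-5-chloro-4-hydroxy-3-[methoxy(methyl)carbamoyl]pentanoate | CC(C)(C)OC(=O)C[C@H]([C@@H](O)CCl)C(=O)N(C)OC | intermediate
19 | [(1E,5E)-2,6-dimethylundeca-1,5-dien-9-yn-1-yl]lithium (formed in the flask) | CC#CCC/C(C)=C/CC/C(C)=C/[Li] | intermediate
20 | chloromagnesium alkoxide of 18 (formed in the flask) | CC(C)(C)OC(=O)C[C@H]([C@@H](O[Mg]Cl)CCl)C(=O)N(C)OC | intermediate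
21 | tert-butyl (3R,5E,9E)-3-[(1R)-2-chloro-1-hydroxyethyl]-6,10-dimethyl-4-oxopentadeca-5,9-dien-13-ynoate | CC#CCC/C(C)=C/CC/C(C)=C/C(=O)[C@H](CC(=O)OC(C)(C)C)[C@@H](O)CCl | intermediate
22 | cyclic diethylboron chelate of 21, boron bridging O14 and the C2 carbonyl oxygen (formed in the flask) | CC#CCC/C(C)=C/CC/C(C)=C/C1=[O+][B-](CC)(CC)O[C@@H](CCl)[C@H]1CC(=O)OC(C)(C)C | intermediate
23 | tert-butyl (3S,4R,5E,9E)-3-[(1R)-2-chloro-1-hydroxyethyl]-4-hydroxy-6,10-dimethylpentadeca-5,9-dien-13-ynoate | CC#CCC/C(C)=C/CC/C(C)=C/[C@@H](O)[C@H](CC(=O)OC(C)(C)C)[C@@H](O)CCl | intermediate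
24 | tert-butyl (3S,4R,5E,9E)-4-hydroxy-6,10-dimethyl-3-[(2R)-oxiran-2-yl]pentadeca-5,9-dien-13-ynoate | CC#CCC/C(C)=C/CC/C(C)=C/[C@@H](O)[C@H](CC(=O)OC(C)(C)C)[C@@H]1CO1 | intermediate
25 | tert-butyl (3S,4S)-4-hydroxy-4-{(2R,3R)-3-methyl-3-[(3E)-4-methylnon-3-en-7-yn-1-yl]oxiran-2-yl}-3-[(2R)-oxiran-2-yl]butanoate | CC#CCC/C(C)=C/CC[C@@]1(C)O[C@@H]1[C@@H](O)[C@H](CC(=O)OC(C)(C)C)[C@@H]1CO1 | intermediate
26 | (4R,5S)-5-{(2R,3R)-3-methyl-3-[(3E)-4-methylnon-3-en-7-yn-1-yl]oxiran-2-yl}-4-[(2R)-oxiran-2-yl]oxolan-2-one | CC#CCC/C(C)=C/CC[C@@]1(C)O[C@@H]1[C@H]1OC(=O)C[C@@H]1[C@@H]1CO1 | intermediate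
27 | (1R,2S,3R,4R,7E,11E,14S)-3,4-epoxy-14-hydroxycembra-7,11-dien-16,2-olide | C1C(=O)O[C@H]2[C@H]1[C@@H](O)C/C(C)=C/CC/C(C)=C/CC[C@@]1(C)O[C@H]21 | intermediate
28 | 14-O-triethylsilyl ether of 27 | C1C(=O)O[C@H]2[C@H]1[C@@H](O[Si](CC)(CC)CC)C/C(C)=C/CC/C(C)=C/CC[C@@]1(C)O[C@H]21 | intermediate
29 | 15-[(dimethylamino)methyl] derivative of 28, C15 epimers (formed in the flask) | CN(C)CC1C(=O)O[C@H]2[C@H]1[C@@H](O[Si](CC)(CC)CC)C/C(C)=C/CC/C(C)=C/CC[C@@]1(C)O[C@H]21 | intermediate
30 | N-methyl ammonium iodide of 29 (formed in the flask) | C[N+](C)(C)CC1C(=O)O[C@H]2[C@H]1[C@@H](O[Si](CC)(CC)CC)C/C(C)=C/CC/C(C)=C/CC[C@@]1(C)O[C@H]21.[I-] | intermediate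
31 | 14-O-triethylsilyl ether of 32 | C=C1C(=O)O[C@H]2[C@H]1[C@@H](O[Si](CC)(CC)CC)C/C(C)=C/CC/C(C)=C/CC[C@@]1(C)O[C@H]21 | intermediate
32 | (1R,2S,3R,4R,7E,11E,14S)-3,4-epoxy-14-hydroxycembra-7,11,15(17)-trien-16,2-olide | C=C1C(=O)O[C@H]2[C@H]1[C@@H](O)C/C(C)=C/CC/C(C)=C/CC[C@@]1(C)O[C@H]21 | intermediate
33 | (1R,2S,3R,4R,7E,11E,14S)-14-acetoxy-3,4-epoxycembra-7,11,15(17)-trien-16,2-olide (CNP0294029.1) | C=C1C(=O)O[C@H]2[C@H]1[C@@H](OC(C)=O)C/C(C)=C/CC/C(C)=C/CC[C@@]1(C)O[C@H]21 | target

## Step count and least certain steps

Total: 18 steps. Longest linear sequence: 15 steps (steps 1–5 and 9–18, from 1); steps 6–8 are the side branch from 11 that joins at step 9.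

**Step 14 (key step).** The most likely failures are three. The alkyne may bond through C11 instead of C12, because a methyl and a methylene substituent differ little, which would give the 13-membered ring with an exocyclic ethylidene. Ring closure may be slow enough for intermolecular coupling to take over. Nickel and phosphine may isomerise the terminal oxirane to an aldehyde, which would then couple with the alkyne as an aldehyde. The fallback uses known chemistry, sets out from 26 and returns at 27. The terminal oxirane of 26 would be opened at C13 with diethyl(prop-1-yn-1-yl)alane (from prop-1-ynyllithium and Et2AlCl, toluene, 0 °C), a reagent that spares lactones, to give the diyne alcohol F1. Ring-closing alkyne metathesis with Mo(≡CC6H4OMe)(OSiPh3)3 (toluene, 5 Å molecular sieves, high dilution) would give the cycloalkyne F2. The C14 hydroxyl would then direct trans-hydrostannation ([Cp*RuCl]4, Bu3SnH, CH2Cl2) to the alkenylstannane F3, with tin on C12 and hydrogen on C11. Methyl-for-tin exchange (MeI, Pd(PPh3)4, CuO2CC4H3S (monovalent copper thiophene-2-carboxylate), Ph2PO2NBu4, DMF) would give 27.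

**Step 13.** Acyl transfer to the hindered tert-butyl ester may be slower than alkoxide-driven oxirane chemistry: Payne migration, attack of O2 on the terminal oxirane, or closure of a cyclopropane by the ester enolate on C14. The fallback sets out from 25 and returns at 26. i-Bu2AlH (CH2Cl2, −78 °C) would reduce the ester to the aldehyde, which closes onto O2 as the lactol F4; PhI(OAc)2 with catalytic TEMPO (CH2Cl2, rt) would oxidise F4 to 26 under neutral conditions.

**Step 9.** The alkenyllithium may be lost by proton transfer from the positions α to the ester or the amide or by attack on the ester, and the metal alkoxide may close onto the chloride or undergo retro-aldol cleavage if the mixture warms. The fallback sets out from 18 and returns at 21. The hydroxyl would be silylated (Et3SiCl, imidazole, DMF) to the silyl ether F5; addition of 19 at −78 °C would give the silyloxy enone F6; AcOH/THF/H2O at rt would free the hydroxyl to give 21.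

**Step 16.** Aminomethylation of the hindered enolate next to the C14 silyloxy group may stall, or the quaternisation–elimination may be incomplete. The fallback sets out from 28 and returns at 31. The lithium enolate of 28 (LiN(i-Pr)2, THF, −78 °C) would be trapped with monomeric formaldehyde, the smallest electrophile, to give the hydroxymethyl lactone F7; MsCl/Et3N (CH2Cl2, 0 °C) would give the mesylate F8, and DBU would eliminate it to 31.

## Further compounds

F1 | step 14 | (4R,5S)-4-[(1S)-1-hydroxyhex-4-yn-1-yl]-5-{(2R,3R)-3-methyl-3-[(3E)-4-methylnon-3-en-7-yn-1-yl]oxiran-2-yl}oxolan-2-one | CC#CCC/C(C)=C/CC[C@@]1(C)O[C@@H]1[C@H]1OC(=O)C[C@@H]1[C@@H](O)CC#CC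
F2 | step 14 | 11,12-didehydro-20-nor analogue of 27 (14-membered cycloalkyne, C11≡C12) | C1C(=O)O[C@H]2[C@H]1[C@@H](O)CC#CCC/C(C)=C/CC[C@@]1(C)O[C@H]21
F3 | step 14 | 12-tributylstannyl-20-nor analogue of 27 (tin on C12, hydrogen on C11, ring carbons trans) | C1C(=O)O[C@H]2[C@H]1[C@@H](O)C/C([Sn](CCCC)(CCCC)CCCC)=C/CC/C(C)=C/CC[C@@]1(C)O[C@H]21
F4 | step 13 | (4R,5S)-5-{(2R,3R)-3-methyl-3-[(3E)-4-methylnon-3-en-7-yn-1-yl]oxiran-2-yl}-4-[(2R)-oxiran-2-yl]oxolan-2-ol (anomers) | CC#CCC/C(C)=C/CC[C@@]1(C)O[C@@H]1[C@H]1OC(O)C[C@@H]1[C@@H]1CO1
F5 | step 9 | tert-butyl (3R,4R)-5-chloro-3-[methoxy(methyl)carbamoyl]-4-[(triethylsilyl)oxy]pentanoate | CC(C)(C)OC(=O)C[C@H]([C@@H](O[Si](CC)(CC)CC)CCl)C(=O)N(C)OC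
F6 | step 9 | tert-butyl (3R,5E,9E)-3-{(1R)-2-chloro-1-[(triethylsilyl)oxy]ethyl}-6,10-dimethyl-4-oxopentadeca-5,9-dien-13-ynoate | CC#CCC/C(C)=C/CC/C(C)=C/C(=O)[C@H](CC(=O)OC(C)(C)C)[C@@H](O[Si](CC)(CC)CC)CCl
F7 | step 16 | 15-(hydroxymethyl) derivative of 28 (C15 epimers) | OCC1C(=O)O[C@H]2[C@H]1[C@@H](O[Si](CC)(CC)CC)C/C(C)=C/CC/C(C)=C/CC[C@@]1(C)O[C@H]21
F8 | step 16 | methanesulfonate of F7 | CS(=O)(=O)OCC1C(=O)O[C@H]2[C@H]1[C@@H](O[Si](CC)(CC)CC)C/C(C)=C/CC/C(C)=C/CC[C@@]1(C)O[C@H]21
A1 | alternative 1 | 16-membered allyl β-keto ester macrolactone (carboxylate bridging C5 and C6; C3 p-methoxybenzyl ether, C14 tert-butyldimethylsilyl ether) | COc1ccc(CO[C@@H]2C(=O)CC(=O)OC/C=C(C)/CC/C=C(C)/C[C@H](O[Si](C)(C)C(C)(C)C)[C@H]3CC(=O)O[C@H]23)cc1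
A2 | alternative 1 | 14-membered C4 ketone (C3 p-methoxybenzyl ether, C14 tert-butyldimethylsilyl ether, C1–C2 lactone) | COc1ccc(CO[C@@H]2C(=O)CC/C=C(C)/CC/C=C(C)/C[C@H](O[Si](C)(C)C(C)(C)C)[C@H]3CC(=O)O[C@H]23)cc1
A3 | alternative 2 | acyclic diyne with methyl-capped alkynes at C11 and C12, exo-methylene lactone and free C14 hydroxyl | C=C1C(=O)O[C@@H]([C@H]1[C@@H](O)CC#CC)[C@H]1O[C@]1(C)CC/C=C(C)/CCC#CC
A4 | alternative 2 | 14-membered C11–C12 cycloalkyne with exo-methylene lactone and free C14 hydroxyl | C=C1C(=O)O[C@H]2[C@H]1[C@@H](O)CC#CCC/C(C)=C/CC[C@@]1(C)O[C@H]21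
A5 | alternative 3 | saturated lactone with C14 formyl group on C1 and (E)-2-methyl-1,3-diene at C10–C13 | O=C[C@H]1CC(=O)O[C@@H]1[C@H]1O[C@]1(C)CC/C=C(C)/C/C=C/C(C)=C
A6 | alternative 3 | macrocyclic C14 triethylsilyl ether of the saturated lactone (identical with 28) | C1C(=O)O[C@H]2[C@H]1[C@@H](O[Si](CC)(CC)CC)C/C(C)=C/CC/C(C)=C/CC[C@@]1(C)O[C@H]21
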